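**Plan**
1. Retrosynthetic cuts: the O–CH3 bond, the three pyrrole C–Br bonds and the N–SO2Ph bond are functional-group operations. The skeletal cut opens the bromophenol ring at C2'–C3' and C1'–C6', with CO2 restored across C3'/C6'. The last cut is the alkyne–pyrrole C2 bond.
2. Enabling feature: the benzene ring is numbered C1' (pyrrolyl), C2' (O), C3' (Br), C4' (H), C5' (Br), C6' (H). The segment C3'–C6' repeats the Br/H/Br/H pattern of the diene carbons C3–C6 of 3,5-dibromo-2-pyrone. The pair C1'–C2' (one hetaryl carbon, one oxygenated carbon) is an ynol ether, so no redox step is needed after CO2 loss.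
3. Forward order: the pyrrole ring is bought and the alkyne is attached to it. The benzene ring is the only ring built (step 5). N-Desulfonylation, threefold pyrrole bromination and O-demethylation follow.
4. The ynol ether is carried as its methyl ether. It has no β-hydrogen, so heating cannot trigger retro-ene collapse to a ketene; it is also the smallest group next to the C3–Br terminus and is cleaved by BBr3.
5. Stereochemistry: none has to be set.

Key step: step 5

Remark: the target has no stereocentre and its aryl–pyrrole axis rotates freely. It is therefore one achiral compound, and the demand for a single enantiomer is met without stereocontrol.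

**Step 1**
Reactants: 1 coumalic acid (2-oxo-2H-pyran-5-carboxylic acid)
Product: 3 3,5-dibromo-2H-pyran-2-one, via 5-bromo-2H-pyran-2-one 2 (not isolated)
Conditions: NBS (2.5 equiv), Bu4NBr (5 mol %), CHCl3, 50 °C
Reagents that add atoms: N-bromosuccinimide, O=C1CCC(=O)N1Br
Why: Hunsdiecker-type bromodecarboxylation of the C5 acid gives the 5-bromopyrone, whose most enol-like position C3 is then brominated electrophilically in the same pot, a standard one-pot entry to this pyrone.

**Step 2**
Reactants: 4 1-(phenylsulfonyl)-1H-pyrrole
Product: 6 2-iodo-1-(phenylsulfonyl)-1H-pyrrole, via 2-lithio-1-(phenylsulfonyl)pyrrole 5 (not isolated)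
Conditions: LDA (commercial solution, 1.1 equiv), THF, −78 °C; then I2, −78 °C → rt
Reagents that add atoms: iodine, II
Why: In this directed α-lithiation the N-sulfonyl group acidifies C2–H and coordinates the base there, and iodinolysis of the aryllithium fixes the halide at C2, the electron-poor nitrogen substituent keeping the 2-iodopyrrole stable enough to handle.

**Step 3**
Reactants: 7 trichloroethylene
Product: 9 (E)-1,2-dichloro-1-methoxyethene, via dichloroacetylene 8 (not isolated)
Conditions: KOMe (1.05 equiv), THF, N2, −40 °C → rt; distillation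
Reagents that add atoms: potassium methoxide, [K+].[O-]C
Why: Base-induced dehydrochlorination gives dichloroacetylene (kept in solution under nitrogen), to which methoxide/methanol adds in anti fashion (hence the E alkene, a geometry erased in step 4), the established first stage of the trichloroethylene route to alkynyl ethers.

**Step 4**
Reactants: 9 (E)-1,2-dichloro-1-methoxyethene; 6 2-iodo-1-(phenylsulfonyl)-1H-pyrrole
Product: 13 2-(methoxyethynyl)-1-(phenylsulfonyl)-1H-pyrrole, via chloro(methoxy)ethyne 10 (not isolated), via lithium methoxyacetylide 11 (not isolated), via (methoxyethynyl)zinc chloride 12 (not isolated)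
Conditions: 9 (1.3 equiv), n-BuLi (2.0 equiv per 9), THF, −78 → −40 °C; ZnCl2, → 0 °C; 6, Pd(PPh3)4 (5 mol %), THF, rt; chromatography on Et3N-deactivated silica
Reagents that add atoms: none
Why: Loss of HCl and chlorine–lithium exchange with two equivalents of n-BuLi unmask the alkoxyacetylide, and its zinc derivative undergoes Negishi coupling with the aryl iodide under neutral, anhydrous conditions that spare the acid-labile ynol ether and the base-labile sulfonamide, a known way to aryl alkynyl ethers.

**Step 5**
Reactants: 3 3,5-dibromo-2H-pyran-2-one; 13 2-(methoxyethynyl)-1-(phenylsulfonyl)-1H-pyrrole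
Product: 15 2-(3,5-dibromo-2-methoxyphenyl)-1-(phenylsulfonyl)-1H-pyrrole, via bridged dienyl lactone 14 (not isolated)
Conditions: 3 (1.0 equiv), 13 (1.3 equiv), BHT (cat.), 4 Å MS, PhMe (degassed), sealed tube, 110 °C
Reagents that add atoms: none
Why: The electron-poor pyrone diene and the electron-rich alkyne combine in an asynchronous inverse-electron-demand [4+2] cycloaddition in which the nucleophilic, pyrrole-bearing alkyne carbon bonds to pyrone C6 (future C1'–C6') and the oxygen-bearing carbon to C3 (future C2'–C3'), and the bridged dienyl lactone 14 then expels CO2 by retro-[4+2] at the reaction temperature, which makes arene formation irreversible. The closest known reaction type is the Diels–Alder/CO2-extrusion benzannulation of 2-pyrones with alkynes, heteroatom-substituted ones included, together with the cycloadditions of 3,5-dibromo-2-pyrone to enol ethers; the hetaryl ynol ether is a new partner within that class. The one ring formed, the six-membered carbocycle, is closed by intermolecular [4+2] cycloaddition, both σ-bonds arising in one operation rather than by cyclisation of a chain. No stereocentre survives, since the two bridgeheads of racemic 14 become sp2 carbons of the benzene ring. The step needs regioselectivity (oxygen next to C3'–Br, pyrrole next to C6'–H), which is secured by the match between the methoxy-polarised alkyne and C6 as the vinylogous acceptor end of the dienolide, the orientation that enol ethers also follow, and is reinforced sterically because the bulky pyrrolyl carbon meets the unsubstituted C6–H terminus. The methyl group has no β-hydrogen, so the retro-ene loss of alkene that limits ethyl and tert-butyl ynol ethers cannot occur at 110 °C, and the N-sulfonyl group keeps the pyrrole from competing as nucleophile or diene.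

**Step 6**
Reactants: 15 2-(3,5-dibromo-2-methoxyphenyl)-1-(phenylsulfonyl)-1H-pyrrole
Product: 16 2-(3,5-dibromo-2-methoxyphenyl)-1H-pyrrole
Conditions: NaOH (5 equiv), H2O–1,4-dioxane, 80 °C
Reagents that add atoms: none
Why: Hydroxide attacks sulfur and expels the stabilised pyrrolide (hydrolysis of an N-sulfonylazole), while the aryl bromides and the methyl ether are inert and the absence of methanol rules out N-methylation by a sulfonate ester.

**Step 7**
Reactants: 16 2-(3,5-dibromo-2-methoxyphenyl)-1H-pyrrole
Product: 19 2,3,4-tribromo-5-(3,5-dibromo-2-methoxyphenyl)-1H-pyrrole, via 5-bromopyrrole intermediate 17 (not isolated), via 4,5-dibromopyrrole intermediate 18 (not isolated)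
Conditions: NBS (3.05 equiv), THF, −78 °C → rt, dark
Reagents that add atoms: N-bromosuccinimide, O=C1CCC(=O)N1Br
Why: Electrophilic aromatic substitution on the π-excessive NH-pyrrole is far faster than on the anisole ring, which is deactivated by two bromines and has every position ortho and para to OMe occupied, so three equivalents of NBS should fill the free α-position and then the two β-positions of the pyrrole.

**Step 8**
Reactants: 19 2,3,4-tribromo-5-(3,5-dibromo-2-methoxyphenyl)-1H-pyrrole
Product: 21 pentabromopseudilin, 2,4-dibromo-6-(3,4,5-tribromo-1H-pyrrol-2-yl)phenol, via aryloxydibromoborane 20 (not isolated)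
Conditions: BBr3 (3 equiv), CH2Cl2, −78 °C → rt; then ice-water
Reagents that add atoms: none
Why: In this Lewis-acid ether cleavage boron coordinates to the methoxy oxygen, bromide removes the methyl group by SN2 and aqueous work-up hydrolyses the aryl borate, conditions under which aryl and pyrrolyl C–Br bonds are expected to persist.

**Compound list**
1 | coumalic acid | O=C(O)c1ccc(=O)oc1 | starting material
2 | 5-bromo-2H-pyran-2-one | O=c1ccc(Br)co1 | intermediate
3 | 3,5-dibromo-2H-pyran-2-one | O=c1occ(Br)cc1Br | intermediate
4 | 1-(phenylsulfonyl)-1H-pyrrole | O=S(=O)(c1ccccc1)n1cccc1 | starting material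
5 | 2-lithio-1-(phenylsulfonyl)-1H-pyrrole | [Li]c1cccn1S(=O)(=O)c1ccccc1 | intermediate
6 | 2-iodo-1-(phenylsulfonyl)-1H-pyrrole | Ic1cccn1S(=O)(=O)c1ccccc1 | intermediate
7 | trichloroethylene | ClC=C(Cl)Cl | starting material
8 | dichloroacetylene | ClC#CCl | intermediate
9 | (E)-1,2-dichloro-1-methoxyethene | CO/C(Cl)=C\Cl | intermediate
10 | chloro(methoxy)ethyne | COC#CCl | intermediate
11 | lithium methoxyacetylide | COC#C[Li] | intermediate
12 | (methoxyethynyl)zinc chloride | COC#C[Zn]Cl | intermediate
13 | 2-(methoxyethynyl)-1-(phenylsulfonyl)-1H-pyrrole | COC#Cc1cccn1S(=O)(=O)c1ccccc1 | intermediate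
14 | (±)-4,7-dibromo-5-methoxy-6-[1-(phenylsulfonyl)-1H-pyrrol-2-yl]-2-oxabicyclo[2.2.2]octa-5,7-dien-3-one | O=C1OC2C(Br)=CC1(Br)C(OC)=C2c1cccn1S(=O)(=O)c1ccccc1 | intermediate
15 | 2-(3,5-dibromo-2-methoxyphenyl)-1-(phenylsulfonyl)-1H-pyrrole | COc1c(Br)cc(Br)cc1-c1cccn1S(=O)(=O)c1ccccc1 | intermediate
16 | 2-(3,5-dibromo-2-methoxyphenyl)-1H-pyrrole | COc1c(Br)cc(Br)cc1-c1ccc[nH]1 | intermediate
17 | 2-bromo-5-(3,5-dibromo-2-methoxyphenyl)-1H-pyrrole | COc1c(Br)cc(Br)cc1-c1ccc(Br)[nH]1 | intermediate
18 | 2,3-dibromo-5-(3,5-dibromo-2-methoxyphenyl)-1H-pyrrole | COc1c(Br)cc(Br)cc1-c1cc(Br)c(Br)[nH]1 | intermediate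
19 | 2,3,4-tribromo-5-(3,5-dibromo-2-methoxyphenyl)-1H-pyrrole | COc1c(Br)cc(Br)cc1-c1[nH]c(Br)c(Br)c1Br | intermediate
20 | dibromo[2,4-dibromo-6-(3,4,5-tribromo-1H-pyrrol-2-yl)phenoxy]borane | BrB(Br)Oc1c(Br)cc(Br)cc1-c1[nH]c(Br)c(Br)c1Br | intermediate
21 | pentabromopseudilin, 2,4-dibromo-6-(3,4,5-tribromo-1H-pyrrol-2-yl)phenol | Oc1c(Br)cc(Br)cc1-c1[nH]c(Br)c(Br)c1Br | target

**Total step count:** 8
**Longest linear sequence:** 6 steps (2, 4, 5, 6, 7, 8 from compound 4; equally 3, 4, 5, 6, 7, 8 from compound 7)

**Steps most likely to fail**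

Step 5. The internal, hindered ynol ether may oligomerise or be hydrated by adventitious acid faster than it cycloadds, or the reaction may stall at temperatures the pyrone tolerates.
- The fallback sets out from 13 (with 3) and comes back at 15. It forms the same two ring bonds but uses a more nucleophilic dienophile of the same oxidation level.
- Anhydrous methanol with catalytic PPTS should add twice to 13 to give the storable orthoester 2-(2,2,2-trimethoxyethyl)-1-(phenylsulfonyl)-1H-pyrrole F1.
- Heated with 3 in mesitylene with catalytic pivalic acid at about 140 °C, as in the first stage of a Johnson–Claisen rearrangement, F1 should release methanol to give the ketene dimethyl acetal 2-(2,2-dimethoxyethenyl)-1-(phenylsulfonyl)-1H-pyrrole F2.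
- This acetal adds to the pyrone in the same orientation, a well-known reaction of 2-pyrones with 1,1-dialkoxyalkenes, to give the bridged dimethoxy lactone F3.
- Loss of CO2 leads to the dimethoxycyclohexadiene F4, and elimination of methanol aromatises it to 15.

Step 4. The alkynylzinc reagent may undergo protodemetalation or homocoupling, oxidative addition next to the bulky sulfonyl group may be sluggish, and the ynol ether may hydrolyse during isolation.
- The fallback sets out from 4 by way of 5 and comes back at 13. It makes steps 2 and 3 unnecessary and builds the triple bond by elimination instead of cross-coupling.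
- The lithio compound 5 is acylated with N,2-dimethoxy-N-methylacetamide (Weinreb ketone synthesis) to give 2-methoxy-1-[1-(phenylsulfonyl)-1H-pyrrol-2-yl]ethan-1-one F5.
- LiHMDS and PhNTf2 in THF should convert it, through the chelated enolate, into the (Z)-enol triflate F6.
- In F6 the vinylic hydrogen stands anti to the triflate, so KOt-Bu at −78 °C should eliminate it to 13.

Step 8. Acid released during cleavage and quench may cause protodebromination or bromine migration on the tribromopyrrole, and boron–nitrogen complexation may slow the demethylation.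
- The fallback sets out from 15 and comes back at 21. It reorders the endgame so that the Lewis acid meets only a bromine-free, sulfonyl-deactivated pyrrole.
- BBr3 in CH2Cl2 converts 15 through the N-sulfonylated aryloxydibromoborane F7 into 2,4-dibromo-6-[1-(phenylsulfonyl)-1H-pyrrol-2-yl]phenol F8.
- Aqueous NaOH in dioxane removes the sulfonyl group to give 2,4-dibromo-6-(1H-pyrrol-2-yl)phenol F9.
- All ortho and para positions of this phenol ring are blocked. Three equivalents of NBS in THF at low temperature should therefore brominate the pyrrole through the 5-bromopyrrolyl phenol F10 and the 4,5-dibromopyrrolyl phenol F11 to give 21 directly.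

**Further compounds**
F1 | step 5 | 2-(2,2,2-trimethoxyethyl)-1-(phenylsulfonyl)-1H-pyrrole | COC(OC)(OC)Cc1cccn1S(=O)(=O)c1ccccc1
F2 | step 5 | 2-(2,2-dimethoxyethenyl)-1-(phenylsulfonyl)-1H-pyrrole | COC(OC)=Cc1cccn1S(=O)(=O)c1ccccc1
F3 | step 5 | (±)-4,7-dibromo-5,5-dimethoxy-6-[1-(phenylsulfonyl)-1H-pyrrol-2-yl]-2-oxabicyclo[2.2.2]oct-7-en-3-one (configuration at C6 of no consequence) | O=C1OC2C(Br)=CC1(Br)C(OC)(OC)C2c1cccn1S(=O)(=O)c1ccccc1
F4 | step 5 | (±)-2-(3,5-dibromo-6,6-dimethoxycyclohexa-2,4-dien-1-yl)-1-(phenylsulfonyl)-1H-pyrrole | COC1(OC)C(Br)=CC(Br)=CC1c1cccn1S(=O)(=O)c1ccccc1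
F5 | step 4 | 2-methoxy-1-[1-(phenylsulfonyl)-1H-pyrrol-2-yl]ethan-1-one | COCC(=O)c1cccn1S(=O)(=O)c1ccccc1
F6 | step 4 | (Z)-2-methoxy-1-[1-(phenylsulfonyl)-1H-pyrrol-2-yl]ethenyl trifluoromethanesulfonate | CO/C=C(\OS(=O)(=O)C(F)(F)F)c1cccn1S(=O)(=O)c1ccccc1
F7 | step 8 | dibromo{2,4-dibromo-6-[1-(phenylsulfonyl)-1H-pyrrol-2-yl]phenoxy}borane | BrB(Br)Oc1c(Br)cc(Br)cc1-c1cccn1S(=O)(=O)c1ccccc1
F8 | step 8 | 2,4-dibromo-6-[1-(phenylsulfonyl)-1H-pyrrol-2-yl]phenol | Oc1c(Br)cc(Br)cc1-c1cccn1S(=O)(=O)c1ccccc1
F9 | step 8 | 2,4-dibromo-6-(1H-pyrrol-2-yl)phenol | Oc1c(Br)cc(Br)cc1-c1ccc[nH]1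
F10 | step 8 | 2,4-dibromo-6-(5-bromo-1H-pyrrol-2-yl)phenol | Oc1c(Br)cc(Br)cc1-c1ccc(Br)[nH]1
F11 | step 8 | 2,4-dibromo-6-(4,5-dibromo-1H-pyrrol-2-yl)phenol | Oc1c(Br)cc(Br)cc1-c1cc(Br)c(Br)[nH]1
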